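A small charge of coupling partner shows how the products share out: in the grey run, with 0.23 M of partner against 0.50 M of substrate, target, intermediate and isomer of the product end at 43.5% together, near the 46.0% that partner, the limiting reagent there, allows at one to one.

| setting | grey | amber | Saturday's | Friday's |
|---|---|---|---|---|
| substrate | 0.50 M | 0.50 M | 0.50 M | 0.50 M |
| coupling partner | 0.23 M | 0.34 M | 0.450 M | 0.450 M |
| temperature | 29 °C | 37 °C | 25 °C | 40 °C |
| remark | run made earlier | run made earlier |  |  |
| time |  |  | 3.0 h | 3.0 h |

| run | time / min | substrate / % | target / % | intermediate / % | isomer of the product / % |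
|---|---|---|---|---|---|
| grey | 10.0 | 64.2 | 2.9 | 9.4 | 0 |
| grey | 25.0 | 56.1 | 12.8 | 10.6 | 0.2 |
| grey | 50.0 | 49.7 | 23.5 | 13.2 | 0 |
| grey | 80.0 | 44.3 | 25.9 | 12.4 | 1.8 |
| grey | 120 | 43.0 | 29.0 | 12.7 | 1.8 |
| amber | 12.0 | 51.7 | 18.5 | 18.8 | 0 |
| amber | 20.0 | 42.7 | 28.4 | 19.1 | 0.9 |
| amber | 30.0 | 37.8 | 33.0 | 19.9 | 1.4 |
| amber | 40.0 | 33.3 | 35.3 | 21.1 | 1.4 |
| amber | 60.0 | 30.0 | 37.7 | 20.6 | 1.9 |

(each reading ± 1 percentage point)

1. which of these there is most of at the end, counted by the substrate in it, Saturday's (isomer of the product / intermediate / target / substrate)
2. which of these there is most of at the end, counted by the substrate in it, Friday's (isomer of the product / intermediate / target / substrate)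
3. the largest of these amounts at the end, in percent of the substrate charged, Saturday's
4. the largest of these amounts at the end, in percent of the substrate charged, Friday's

- a reading of substrate is of its free form alone

Late in each run the ratio [target]/[intermediate] climbs more slowly, so it is worth freezing, and two ways lead to it. The stock way divides what stands at the last reading, giving 2.28 in the grey run at 29 °C and 1.83 in the amber run at 37 °C. The flow way divides what was gained late, and if the ratio were frozen it would return the same number, but in the amber run it gives 6.20. The flow way is the one that cheats, because its denominator, 1.5 percentage points, is less than two standard deviations of a reading, and in the grey run the same difference from the third reading to the last is −0.5 points. The stock reading is lower in the hotter amber run, though the charge of partner differs between the two runs as well, and ln of the ratio is carried on in a straight line in temperature through them: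

split at 25 °C = 2.55

split at 40 °C = 1.68

This split, the late ratio [target]/[intermediate] at a given temperature, is above one in Saturday's and Friday's flasks, so this reckoning puts target ahead of intermediate in each. With partner at one to one, it caps target at 64.7% in Saturday's flask and 56.5% in Friday's; these are ceilings, not estimates.

The forecast named target for Saturday's flask at 46% and target for Friday's at 53%, holding that intermediate “behaves as a stable side branch”.

Saturday's flask gives target at 52.6%. Friday's flask gives target at 43.3%.

    substrate + coupling partner → intermediate + by-product (k = 0.00110 M⁻¹ s⁻¹, Ea = 74.0 kJ mol⁻¹)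
    intermediate ⇌ target (K = 2.70, k = 6.90 × 10⁻⁴ s⁻¹, Ea = 95.0 kJ mol⁻¹, ΔH = −26.0 kJ mol⁻¹)
    intermediate ⇌ isomer of the product (K = 220, k = 9.80 × 10⁻⁶ s⁻¹, Ea = 98.0 kJ mol⁻¹, ΔH = 14.0 kJ mol⁻¹)
    substrate ⇌ dormant form (K = 0.390, k = 0.00110 s⁻¹, Ea = 78.0 kJ mol⁻¹, ΔH = −38.0 kJ mol⁻¹)
    (constants at 25 °C)

At the end Saturday's flask stands at a split of 2.50 against the reckoned 2.55, and Friday's at 1.65 against 1.68, with its isomer of the product at 19.1%. Friday's flask left until 12 h has substrate at 8.43%, dormant form at 1.58% and isomer of the product at 57.7%, so the remaining 32.3%, shared between target and intermediate by the split, gives target 20.2%. That flask holds target at 20.1% and intermediate at 12.2%, and its largest share is isomer of the product, at 57.7%.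

The earlier runs and the new flask come from a simulation for substances that don't exist; noise was put on by code.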